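## Retrosynthetic overview

1. The last C–C bond is the (E)-styryl link to the 8-coumarinyl unit, made by Heck coupling of a 6-vinylcyclohexene with 8-iodo-7-methoxycoumarin; the vinyl group comes from a ring CO2H via the aldehyde.
2. Key step: the cyclohexene ring, the bond between its two stereocentres and both stereocentres form together in an Ireland–Claisen ring contraction ([3,3]) of the silyl ketene acetal of a 3,6-dimethyl-6-styryl-δ-lactone, which can only react through a boat transition state; the lactone's tertiary C–O stereocentre is consumed.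
3. The styryl lactone comes from a 6-vinyl-δ-lactol by Heck arylation with 6-bromo-7-methoxycoumarin, oxidation and α-methylation.
4. The vinyl lactol is (S)-linalool cut at its trisubstituted alkene (ozonolysis) and lengthened by one carbon (Wittig); its carbinol carbon is the only stereocentre that is bought.
5. Ring order: coumarin of the 6-aryl unit (built) and of the 8-aryl unit (bought as umbelliferone), then the temporary oxane ring, then the cyclohexene ring.

Assumption: (S)-(+)-linalool (coriandrol, the linalool of coriander seed oil) and 5-bromo-2-hydroxy-4-methoxybenzaldehyde are bought; the enantiomeric purity of the linalool is carried through unchanged and can be raised by recrystallising the carboxylic acid formed in step 7.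

## Route

Step 1
Reactants: 1 (S)-(+)-linalool [(3S)-3,7-dimethylocta-1,6-dien-3-ol]
Product: 3 (5S)-5-ethenyl-5-methyloxolan-2-ol (anomer mixture), via ozonide 2 (not isolated)
Conditions: O3 (1.0 equiv), CH2Cl2, −78 °C; then PPh3, −78 °C → rt
Reagents that add atoms: ozone, [O-][O+]=O
Why: Ozonolysis with reductive work-up: ozone adds much faster to the electron-rich trisubstituted alkene than to the vinyl group next to the carbinol, acetone is cut off and the hydroxy aldehyde closes to the lactol, leaving the bought tertiary stereocentre untouched.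

Step 2
Reactants: 3 (5S)-5-ethenyl-5-methyloxolan-2-ol
Product: 5 (6S)-6-ethenyl-6-methyloxan-2-ol (anomer mixture), via enol ether 4 (not isolated)
Conditions: MeOCH2PPh3Cl, KOtBu, THF, 0 °C → rt; then 1 M HCl (aq), THF, rt
Reagents that add atoms: (methoxymethyl)triphenylphosphonium chloride, COC[P+](c1ccccc1)(c1ccccc1)c1ccccc1.[Cl-]; water, O
Why: Wittig methoxymethylenation of the open hydroxy-aldehyde form of the lactol followed by acid hydrolysis of the enol ether is a one-carbon homologation, and the new aldehyde closes on the tertiary hydroxyl to the six-membered lactol without touching the stereocentre.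

Step 3
Reactants: 6 5-bromo-2-hydroxy-4-methoxybenzaldehyde
Product: 8 6-bromo-7-methoxy-2H-chromen-2-one, via hydroxycinnamate ester 7 (not isolated)
Conditions: Ph3P=CHCO2Et, PhNEt2, 215 °C
Reagents that add atoms: ethyl (triphenylphosphoranylidene)acetate, CCOC(=O)C=P(c1ccccc1)(c1ccccc1)c1ccccc1
Why: Wittig olefination of the salicylaldehyde gives the 2-hydroxycinnamate, which at this temperature isomerises about the double bond and lactonises with loss of ethanol to the coumarin.

Step 4
Reactants: 5 (6S)-6-ethenyl-6-methyloxan-2-ol; 8 6-bromo-7-methoxy-2H-chromen-2-one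
Product: 9 (6S)-6-[(E)-2-(7-methoxy-2-oxo-2H-chromen-6-yl)ethenyl]-6-methyloxan-2-ol (anomer mixture)
Conditions: Pd2(dba)3 (2 mol %), [HP(tBu)3]BF4 (8 mol %), Cy2NMe, dioxane, 70 °C
Reagents that add atoms: none
Why: Mizoroki–Heck reaction: the aryl group adds to the terminal vinyl carbon and the only β-hydrogens are benzylic, so the (E)-styrene forms; the ring oxygen of the lactol is a poor leaving group, so the quaternary stereocentre is not ionised.

Step 5
Reactants: 9 (6S)-6-[(E)-2-(7-methoxy-2-oxo-2H-chromen-6-yl)ethenyl]-6-methyloxan-2-ol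
Product: 10 (6S)-6-[(E)-2-(7-methoxy-2-oxo-2H-chromen-6-yl)ethenyl]-6-methyloxan-2-one
Conditions: TEMPO (10 mol %), PhI(OAc)2, CH2Cl2, rt
Reagents that add atoms: none
Why: Oxoammonium (TEMPO) oxidation converts the lactol to the δ-lactone under near-neutral conditions that leave the styrene, the coumarin and the acid-sensitive tertiary allylic C–O bond alone.

Step 6
Reactants: 10 (6S)-6-[(E)-2-(7-methoxy-2-oxo-2H-chromen-6-yl)ethenyl]-6-methyloxan-2-one
Product: 12 (3RS,6S)-6-[(E)-2-(7-methoxy-2-oxo-2H-chromen-6-yl)ethenyl]-3,6-dimethyloxan-2-one, via lithium enolate 11 (not isolated)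
Conditions: LiN(SiMe3)2, THF, −78 °C; then MeI, DMPU, −78 → −40 °C
Reagents that add atoms: iodomethane, CI
Why: Lactone enolate alkylation with a non-nucleophilic amide base that spares the coumarin; the new C3 centre forms as a mixture, which does not matter because it becomes planar in the next step.

Step 7
Reactants: 12 (3RS,6S)-6-[(E)-2-(7-methoxy-2-oxo-2H-chromen-6-yl)ethenyl]-3,6-dimethyloxan-2-one
Product: 15 (1R,2R)-2-(7-methoxy-2-oxo-2H-chromen-6-yl)-1,4-dimethylcyclohex-3-ene-1-carboxylic acid, via trimethylsilyl ketene acetal 13 (not isolated), via trimethylsilyl ester 14 (not isolated)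
Conditions: Me3SiCl, KN(SiMe3)2, THF, −78 °C → rt; then PhMe, 110 °C; then 1 M HCl (aq), THF, rt
Reagents that add atoms: none
Why: Ireland–Claisen ring contraction of a lactone silyl ketene acetal: the endocyclic ketene acetal has a fixed geometry and can reach the (E)-styryl terminus only through a boat [3,3] transition state, so the (6S) C–O stereocentre is transferred suprafacially into both new centres (aryl cis to carboxyl and trans to methyl, 1R,2R) while the cyclohexene ring and its trisubstituted alkene form.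

Step 8
Reactants: 15 (1R,2R)-2-(7-methoxy-2-oxo-2H-chromen-6-yl)-1,4-dimethylcyclohex-3-ene-1-carboxylic acid
Product: 17 (1R,2R)-2-(7-methoxy-2-oxo-2H-chromen-6-yl)-1,4-dimethylcyclohex-3-ene-1-carbaldehyde, via acid chloride 16 (not isolated)
Conditions: 1-chloro-N,N,2-trimethylprop-1-en-1-amine, CH2Cl2, 0 °C → rt; then LiAlH(OtBu)3, THF, −78 °C
Reagents that add atoms: none
Why: Neutral acid chloride formation followed by partial reduction with the bulky, mild hydride LiAlH(OtBu)3 stops at the hindered aldehyde and leaves the coumarin lactone alone; the quaternary α-carbon cannot epimerise.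

Step 9
Reactants: 17 (1R,2R)-2-(7-methoxy-2-oxo-2H-chromen-6-yl)-1,4-dimethylcyclohex-3-ene-1-carbaldehyde
Product: 18 6-[(1S,6S)-6-ethenyl-3,6-dimethylcyclohex-2-en-1-yl]-7-methoxy-2H-chromen-2-one
Conditions: MePPh3Br, KOtBu, THF, 0 °C
Reagents that add atoms: methyltriphenylphosphonium bromide, C[P+](c1ccccc1)(c1ccccc1)c1ccccc1.[Br-]
Why: Wittig methylenation of a non-enolisable aldehyde, which reacts far faster with the small ylide than the coumarin lactone does; the stereocentres are not involved (the descriptors change only through CIP priorities).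

Step 10
Reactants: 19 7-hydroxy-2H-chromen-2-one (umbelliferone)
Product: 20 7-hydroxy-8-iodo-2H-chromen-2-one
Conditions: I2, KI, 20% aq. NH3, 0 °C → rt
Reagents that add atoms: iodine, II
Why: Electrophilic aromatic iodination of the phenoxide goes to C8, the position ortho to the phenoxide oxygen and flanked by the ring oxygen, which is the most nucleophilic carbon of umbelliferone.

Step 11
Reactants: 20 7-hydroxy-8-iodo-2H-chromen-2-one
Product: 21 8-iodo-7-methoxy-2H-chromen-2-one
Conditions: MeI, K2CO3, acetone, reflux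
Reagents that add atoms: iodomethane, CI
Why: Williamson ether synthesis: the phenoxide is methylated by SN2 displacement on iodomethane.

Step 12
Reactants: 18 6-[(1S,6S)-6-ethenyl-3,6-dimethylcyclohex-2-en-1-yl]-7-methoxy-2H-chromen-2-one; 21 8-iodo-7-methoxy-2H-chromen-2-one
Product: 22 6-[(1S,6S)-6-[(E)-2-(7-methoxy-2-oxo-2H-chromen-8-yl)ethenyl]-3,6-dimethylcyclohex-2-en-1-yl]-7-methoxy-2H-chromen-2-one (CNP0287121.2)
Conditions: Pd(OAc)2 (10 mol %), Bu4NCl, NaHCO3, DMF, 85 °C
Reagents that add atoms: none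
Why: Mizoroki–Heck reaction under phosphine-free conditions: the vinyl group sits on a quaternary carbon, so the aryl adds to its terminus and β-hydride elimination can only occur on the benzylic side, giving the (E)-styrene without touching either stereocentre or the ring alkene.

## Compound list

1 | (S)-(+)-linalool, (3S)-3,7-dimethylocta-1,6-dien-3-ol | C=C[C@@](C)(O)CCC=C(C)C | starting material
2 | 3-[(3S)-3-hydroxy-3-methylpent-4-en-1-yl]-5,5-dimethyl-1,2,4-trioxolane (ozonide) | CC1(C)OOC(CC[C@](C)(O)C=C)O1 | intermediate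
3 | (5S)-5-ethenyl-5-methyloxolan-2-ol | OC1CC[C@@](C)(C=C)O1 | intermediate
4 | (3S)-7-methoxy-3-methylhepta-1,6-dien-3-ol (E/Z enol ether) | C=C[C@@](C)(O)CCC=COC | intermediate
5 | (6S)-6-ethenyl-6-methyloxan-2-ol | OC1CCC[C@@](C)(C=C)O1 | intermediate
6 | 5-bromo-2-hydroxy-4-methoxybenzaldehyde | O=Cc1cc(Br)c(OC)cc1O | starting material
7 | ethyl 3-(5-bromo-2-hydroxy-4-methoxyphenyl)prop-2-enoate (E/Z) | CCOC(=O)C=Cc1cc(Br)c(OC)cc1O | intermediate
8 | 6-bromo-7-methoxy-2H-chromen-2-one | COc1cc2oc(=O)ccc2cc1Br | intermediate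
9 | (6S)-6-[(E)-2-(7-methoxy-2-oxo-2H-chromen-6-yl)ethenyl]-6-methyloxan-2-ol | OC1CCC[C@@](C)(/C=C/c2cc3ccc(=O)oc3cc2OC)O1 | intermediate
10 | (6S)-6-[(E)-2-(7-methoxy-2-oxo-2H-chromen-6-yl)ethenyl]-6-methyloxan-2-one | O=C1CCC[C@@](C)(/C=C/c2cc3ccc(=O)oc3cc2OC)O1 | intermediate
11 | lithium enolate of 10 | [Li+].[O-]C1=CCC[C@@](C)(/C=C/c2cc3ccc(=O)oc3cc2OC)O1 | intermediate
12 | (3RS,6S)-6-[(E)-2-(7-methoxy-2-oxo-2H-chromen-6-yl)ethenyl]-3,6-dimethyloxan-2-one | O=C1C(C)CC[C@@](C)(/C=C/c2cc3ccc(=O)oc3cc2OC)O1 | intermediate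
13 | 6-{(E)-2-[(2S)-2,5-dimethyl-6-(trimethylsilyloxy)-3,4-dihydro-2H-pyran-2-yl]ethenyl}-7-methoxy-2H-chromen-2-one | C[Si](C)(C)OC1=C(C)CC[C@@](C)(/C=C/c2cc3ccc(=O)oc3cc2OC)O1 | intermediate
14 | trimethylsilyl (1R,2R)-2-(7-methoxy-2-oxo-2H-chromen-6-yl)-1,4-dimethylcyclohex-3-ene-1-carboxylate | COc1cc2oc(=O)ccc2cc1[C@H]1C=C(C)CC[C@@]1(C)C(=O)O[Si](C)(C)C | intermediate
15 | (1R,2R)-2-(7-methoxy-2-oxo-2H-chromen-6-yl)-1,4-dimethylcyclohex-3-ene-1-carboxylic acid | COc1cc2oc(=O)ccc2cc1[C@H]1C=C(C)CC[C@@]1(C)C(O)=O | intermediate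
16 | (1R,2R)-2-(7-methoxy-2-oxo-2H-chromen-6-yl)-1,4-dimethylcyclohex-3-ene-1-carbonyl chloride | COc1cc2oc(=O)ccc2cc1[C@H]1C=C(C)CC[C@@]1(C)C(Cl)=O | intermediate
17 | (1R,2R)-2-(7-methoxy-2-oxo-2H-chromen-6-yl)-1,4-dimethylcyclohex-3-ene-1-carbaldehyde | COc1cc2oc(=O)ccc2cc1[C@H]1C=C(C)CC[C@@]1(C)C=O | intermediate
18 | 6-[(1S,6S)-6-ethenyl-3,6-dimethylcyclohex-2-en-1-yl]-7-methoxy-2H-chromen-2-one | COc1cc2oc(=O)ccc2cc1[C@H]1C=C(C)CC[C@@]1(C)C=C | intermediate
19 | 7-hydroxy-2H-chromen-2-one (umbelliferone) | O=c1ccc2ccc(O)cc2o1 | starting material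
20 | 7-hydroxy-8-iodo-2H-chromen-2-one | O=c1ccc2ccc(O)c(I)c2o1 | intermediate
21 | 8-iodo-7-methoxy-2H-chromen-2-one | COc1ccc2ccc(=O)oc2c1I | intermediate
22 | 6-[(1S,6S)-6-[(E)-2-(7-methoxy-2-oxo-2H-chromen-8-yl)ethenyl]-3,6-dimethylcyclohex-2-en-1-yl]-7-methoxy-2H-chromen-2-one | COc1cc2oc(=O)ccc2cc1[C@H]1C=C(C)CC[C@@]1(C)/C=C/c1c(OC)ccc2ccc(=O)oc12 | target

## Step count and risks

Total steps: 12. Longest linear sequence: 9 (steps 1, 2, 4, 5, 6, 7, 8, 9, 12).

**Step 7 (ring-contracting Claisen).** The risks are enolisation next to the coumarin and ionisation of the tertiary allylic C–O bond instead of a concerted rearrangement, which would cost enantiopurity. The fallback runs the same ring contraction without base at the aldehyde oxidation level. It sets out from 12: iBu2AlH (1.0 equiv, CH2Cl2, −78 °C), which reduces the saturated δ-lactone ahead of the conjugated coumarin carbonyl, gives (3RS,6S)-6-[(E)-2-(7-methoxy-2-oxo-2H-chromen-6-yl)ethenyl]-3,6-dimethyloxan-2-ol F4. MsCl and Et3N then dehydrate it to the cyclic enol ether 6-{(E)-2-[(2S)-2,5-dimethyl-3,4-dihydro-2H-pyran-2-yl]ethenyl}-7-methoxy-2H-chromen-2-one F5. Heating F5 in xylene at 140 °C brings about the Claisen rearrangement of the 2-alkenyl-dihydropyran through the same boat geometry and gives the aldehyde directly, so the fallback comes back to the route at 17 and replaces steps 7 and 8.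

**Step 12 (final Heck).** A di-ortho-substituted aryl iodide has to couple with a vinyl group on a quaternary carbon beside a bulky aryl group. The fallback turns the coupling into a Suzuki reaction. It sets out from 17: dimethyl (1-diazo-2-oxopropyl)phosphonate with K2CO3 in MeOH (Ohira–Bestmann) gives 6-[(1S,6R)-6-ethynyl-3,6-dimethylcyclohex-2-en-1-yl]-7-methoxy-2H-chromen-2-one F6. Hydroboration with pinacolborane catalysed by Cp2Zr(H)Cl gives the (E)-alkenylboronate 6-[(1S,6S)-3,6-dimethyl-6-[(E)-2-(4,4,5,5-tetramethyl-1,3,2-dioxaborolan-2-yl)ethenyl]cyclohex-2-en-1-yl]-7-methoxy-2H-chromen-2-one F7. Suzuki–Miyaura coupling of F7 with 21 (PdCl2(dppf), K3PO4, dioxane/H2O, 80 °C, acidic work-up to re-close any opened coumarin) comes back to the route at 22.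

**Step 6 (enolate methylation beside a coumarin).** The enolate may add to the coumarin, or alkylation may be incomplete or go twice. The fallback puts the methyl group in before the coumarin is attached. It sets out from 5: TEMPO and PhI(OAc)2 give (6S)-6-ethenyl-6-methyloxan-2-one F1, and LiN(iPr)2 followed by MeI gives (3RS,6S)-6-ethenyl-3,6-dimethyloxan-2-one F2. Bromide 8 is converted by copper-catalysed halogen exchange (CuI, NaI, trans-N,N'-dimethylcyclohexane-1,2-diamine, dioxane, 110 °C) into 6-iodo-7-methoxy-2H-chromen-2-one F3. A phosphine-free, silver-assisted Heck coupling of F2 with F3 (Pd(OAc)2, Ag2CO3, toluene, 80 °C), in which the silver salt keeps the tertiary allylic C–O bond from being ionised or eliminated, comes back to the route at 12.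

## Further compounds

F1 | step 6 | (6S)-6-ethenyl-6-methyloxan-2-one | O=C1CCC[C@@](C)(C=C)O1
F2 | step 6 | (3RS,6S)-6-ethenyl-3,6-dimethyloxan-2-one | O=C1C(C)CC[C@@](C)(C=C)O1
F3 | step 6 | 6-iodo-7-methoxy-2H-chromen-2-one | COc1cc2oc(=O)ccc2cc1I
F4 | step 7 | (3RS,6S)-6-[(E)-2-(7-methoxy-2-oxo-2H-chromen-6-yl)ethenyl]-3,6-dimethyloxan-2-ol | OC1C(C)CC[C@@](C)(/C=C/c2cc3ccc(=O)oc3cc2OC)O1
F5 | step 7 | 6-{(E)-2-[(2S)-2,5-dimethyl-3,4-dihydro-2H-pyran-2-yl]ethenyl}-7-methoxy-2H-chromen-2-one | CC1=CO[C@](C)(/C=C/c2cc3ccc(=O)oc3cc2OC)CC1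
F6 | step 12 | 6-[(1S,6R)-6-ethynyl-3,6-dimethylcyclohex-2-en-1-yl]-7-methoxy-2H-chromen-2-one | COc1cc2oc(=O)ccc2cc1[C@H]1C=C(C)CC[C@@]1(C)C#C
F7 | step 12 | 6-[(1S,6S)-3,6-dimethyl-6-[(E)-2-(4,4,5,5-tetramethyl-1,3,2-dioxaborolan-2-yl)ethenyl]cyclohex-2-en-1-yl]-7-methoxy-2H-chromen-2-one | COc1cc2oc(=O)ccc2cc1[C@H]1C=C(C)CC[C@@]1(C)/C=C/B1OC(C)(C)C(C)(C)O1
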